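**Plan**

- Retrosynthesis: after removal of four methoxymethyl (MOM) ethers, ring C is cut at O1–C8a and C4–C4a. This gives 3,5-bis(methoxymethoxy)benzyne (ring A) and an O-silylated (S)-β-hydroxy ester that carries ring B, C2, C3 and C4.
- The cut is possible because C8a (bearing O1) and C4a (bearing the C4 carbonyl) are neighbours on ring A and C4a lies beside the C5 oxygen. A 3-alkoxyaryne delivers exactly this pattern when an oxygen nucleophile adds and the resulting aryl anion is acylated.
- The ester is cut at C3–C4 (Claisen methoxycarbonylation of an aryl methyl ketone) and at the aryl–allyl bond (Suzuki–Miyaura coupling with hydrated, protected geranyl acetate).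
- Forward: aryne precursor from phloroglucinol (steps 1–4); side chain from geranyl acetate (steps 5–6); ring B ketone, coupling, β-keto ester, reduction and silylation (steps 7–12); annulation closes ring C, the only ring formed (step 13); acid unmasks the target (step 14).
- Stereochemistry: C2 (S) is set by Noyori–Ikariya transfer hydrogenation of the β-keto ester (step 11) and carried through because the C2–O bond is never broken. The E olefin comes from geranyl acetate.

Key step: step 13

Assumption: the target is read from the SMILES as the (2S)-flavanone with an E side-chain olefin; reagents named without a compound number are taken as commercial.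

**Route**

Step 1
Reactants: 1 phloroglucinol
Product: 2 3,5-bis(methoxymethoxy)phenol
Conditions: MOMCl (2.1 equiv), iPr2NEt, DMF, 0 °C → rt
Reagents that add atoms: chloromethyl methyl ether (MOMCl), COCCl
Why: Base-mediated O-alkylation of the symmetric triphenol is statistical, so two equivalents of MOMCl should give the bis-ether as the main component, separable from the mono- and tris-ethers, which are recycled.

Step 2
Reactants: 2 3,5-bis(methoxymethoxy)phenol
Product: 3 2-bromo-3,5-bis(methoxymethoxy)phenol
Conditions: NBS (1.0 equiv), CH2Cl2, −78 °C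
Reagents that add atoms: N-bromosuccinimide, O=C1CCC(=O)N1Br
Why: Electrophilic aromatic bromination should go to C2 because this position is activated by all three oxygens, is less hindered than C4 between two MOM ethers, and ortho attack is assisted by the free hydroxyl in a non-polar solvent.

Step 3
Reactants: 3 2-bromo-3,5-bis(methoxymethoxy)phenol
Product: 4 [2-bromo-3,5-bis(methoxymethoxy)phenoxy]trimethylsilane
Conditions: HMDS, THF, 70 °C; evaporate
Reagents that add atoms: hexamethyldisilazane, C[Si](C)(C)N[Si](C)(C)C
Why: O-Silylation of a phenol with HMDS gives the aryl trimethylsilyl ether with ammonia as the only by-product, so the crude material can be used after evaporation.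

Step 4
Reactants: 4 [2-bromo-3,5-bis(methoxymethoxy)phenoxy]trimethylsilane
Product: 7 3,5-bis(methoxymethoxy)-2-(trimethylsilyl)phenyl trifluoromethanesulfonate, via aryllithium 5 (not isolated), via lithium phenolate 6 (not isolated)
Conditions: n-BuLi, THF, −78 °C; then Tf2O, −78 °C
Reagents that add atoms: trifluoromethanesulfonic anhydride, O=S(=O)(OS(=O)(=O)C(F)(F)F)C(F)(F)F
Why: Bromine–lithium exchange at −78 °C outruns directed metalation, the ortho-lithio aryl silyl ether 5 undergoes 1,3 O-to-C silyl migration (retro-Brook rearrangement) to phenolate 6, and Tf2O traps the oxygen, which is the standard sequence to 2-silylaryl triflates.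

Step 5
Reactants: 8 geranyl acetate
Product: 10 (2E)-7-hydroxy-3,7-dimethyloct-2-en-1-yl acetate, via organomercurial acetate 9 (not isolated)
Conditions: Hg(OAc)2, THF/H2O (1:1), rt; then NaBH4, 3 M aq. NaOH, 0 °C
Reagents that add atoms: water, O
Why: Oxymercuration–demercuration gives Markovnikov hydration, and the distal 6,7-olefin should react because the 2,3-olefin is deactivated inductively by the allylic acetate.

Step 6
Reactants: 10 (2E)-7-hydroxy-3,7-dimethyloct-2-en-1-yl acetate
Product: 11 (2E)-7-(methoxymethoxy)-3,7-dimethyloct-2-en-1-yl acetate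
Conditions: MOMCl, iPr2NEt, Bu4NI (cat.), CH2Cl2, reflux
Reagents that add atoms: chloromethyl methyl ether (MOMCl), COCCl
Why: MOMCl activated by iodide and a hindered amine base alkylates even tertiary alcohols (acetal-forming O-alkylation), and the allylic acetate is inert to these conditions.

Step 7
Reactants: 12 1-(3-bromo-4-hydroxyphenyl)ethan-1-one
Product: 13 1-[3-bromo-4-(methoxymethoxy)phenyl]ethan-1-one
Conditions: MOMCl, iPr2NEt, CH2Cl2, 0 °C → rt
Reagents that add atoms: chloromethyl methyl ether (MOMCl), COCCl
Why: Standard base-mediated methoxymethylation of an acidic para-acyl phenol.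

Step 8
Reactants: 13 1-[3-bromo-4-(methoxymethoxy)phenyl]ethan-1-one
Product: 14 1-[4-(methoxymethoxy)-3-(4,4,5,5-tetramethyl-1,3,2-dioxaborolan-2-yl)phenyl]ethan-1-one
Conditions: B2pin2, Pd(dppf)Cl2 (3 mol%), KOAc, 1,4-dioxane, 90 °C
Reagents that add atoms: bis(pinacolato)diboron, CC1(C)OB(OC1(C)C)B1OC(C)(C)C(C)(C)O1
Why: Miyaura borylation of aryl bromides under zerovalent palladium catalysis with KOAc tolerates the ketone and the acetal.

Step 9
Reactants: 14 1-[4-(methoxymethoxy)-3-(4,4,5,5-tetramethyl-1,3,2-dioxaborolan-2-yl)phenyl]ethan-1-one, 11 (2E)-7-(methoxymethoxy)-3,7-dimethyloct-2-en-1-yl acetate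
Product: 15 1-{4-(methoxymethoxy)-3-[(2E)-7-(methoxymethoxy)-3,7-dimethyloct-2-en-1-yl]phenyl}ethan-1-one
Conditions: Pd(PPh3)4 (5 mol%), K2CO3, 1,4-dioxane/H2O (5:1), 70 °C
Reagents that add atoms: none
Why: In this Suzuki–Miyaura allyl–aryl coupling zerovalent palladium ionises the allylic acetate to a π-allyl complex, the aryl group is transferred from the base-activated boronate, and reductive elimination at the unsubstituted terminus should give the linear product with the E geometry retained.

Step 10
Reactants: 15 1-{4-(methoxymethoxy)-3-[(2E)-7-(methoxymethoxy)-3,7-dimethyloct-2-en-1-yl]phenyl}ethan-1-one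
Product: 16 methyl 3-{4-(methoxymethoxy)-3-[(2E)-7-(methoxymethoxy)-3,7-dimethyloct-2-en-1-yl]phenyl}-3-oxopropanoate
Conditions: NaH (3 equiv), dimethyl carbonate, THF, 65 °C; AcOH quench
Reagents that add atoms: dimethyl carbonate, COC(=O)OC
Why: Crossed Claisen condensation of the methyl ketone enolate with dimethyl carbonate is driven to completion by irreversible deprotonation of the β-keto ester, and the acetals and the olefin are inert to NaH.

Step 11
Reactants: 16 methyl 3-{4-(methoxymethoxy)-3-[(2E)-7-(methoxymethoxy)-3,7-dimethyloct-2-en-1-yl]phenyl}-3-oxopropanoate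
Product: 17 methyl (3S)-3-hydroxy-3-{4-(methoxymethoxy)-3-[(2E)-7-(methoxymethoxy)-3,7-dimethyloct-2-en-1-yl]phenyl}propanoate
Conditions: RuCl[(S,S)-TsDPEN](p-cymene) (1 mol%), HCO2H/Et3N (5:2), EtOAc, 35 °C
Reagents that add atoms: none
Why: In this Noyori–Ikariya asymmetric transfer hydrogenation the (S,S)-TsDPEN ruthenium hydride should deliver hydride to the Re face of the aryl ketone through the CH–π-organised six-membered transition state established for aryl ketones, which sets the S carbinol centre (future C2) without touching the olefin or the acetals.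

Step 12
Reactants: 17 methyl (3S)-3-hydroxy-3-{4-(methoxymethoxy)-3-[(2E)-7-(methoxymethoxy)-3,7-dimethyloct-2-en-1-yl]phenyl}propanoate
Product: 18 methyl (3S)-3-{4-(methoxymethoxy)-3-[(2E)-7-(methoxymethoxy)-3,7-dimethyloct-2-en-1-yl]phenyl}-3-[(trimethylsilyl)oxy]propanoate
Conditions: TMSCl, imidazole, CH2Cl2, 0 °C; filter, evaporate
Reagents that add atoms: chlorotrimethylsilane, C[Si](C)(C)Cl
Why: Silylation of a secondary alcohol with TMSCl and imidazole is fast at 0 °C and leaves the stereocentre untouched, and the labile ether is used without chromatography.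

Step 13
Reactants: 18 methyl (3S)-3-{4-(methoxymethoxy)-3-[(2E)-7-(methoxymethoxy)-3,7-dimethyloct-2-en-1-yl]phenyl}-3-[(trimethylsilyl)oxy]propanoate, 7 3,5-bis(methoxymethoxy)-2-(trimethylsilyl)phenyl trifluoromethanesulfonate
Product: 20 (2S)-5,7-bis(methoxymethoxy)-2-{4-(methoxymethoxy)-3-[(2E)-7-(methoxymethoxy)-3,7-dimethyloct-2-en-1-yl]phenyl}-2,3-dihydro-4H-chromen-4-one, via 3,5-bis(methoxymethoxy)benzyne 19 (not isolated)
Conditions: 18 (1.0 equiv), 7 (1.5 equiv), tetrabutylammonium difluorotriphenylsilicate (TBAT, 1.5 equiv, added over 2 h), THF, 0 °C → rt; aq. NH4Cl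
Reagents that add atoms: none
Why: Proposed new method: fluoride from TBAT removes the aryl silyl group of 7 to release aryne 19 and cleaves the O–Si bond of 18 to give the secondary alkoxide with no proton source present; the alkoxide adds to the aryne carbon remote from the neighbouring methoxymethoxy group (future C8a), which places the aryl anion at C4a beside the C5 oxygen. That anion closes ring C by 6-exo-trig nucleophilic acyl substitution on the methyl ester (C4–C4a after O1–C8a), and the methoxide set free is silylated by further 18 or 7 to methoxytrimethylsilane while releasing the next alkoxide or aryne, so no stoichiometric strong base accumulates that could enolise the flavanone and open it by retro-oxa-Michael reaction. The closest known reaction types are the fluoride-triggered annulation of arynes with ortho-hydroxy-, ortho-amino- and ortho-mercaptobenzoate esters to xanthones, acridones and thioxanthones and the insertion of arynes into carboxylic acid C–O bonds that gives ortho-hydroxyaryl ketones; an aliphatic β-oxy ester has not been shown as the partner. No stereocentre is formed: the C2–O bond of 18 is never broken, so the S configuration from step 11 is carried into 20. The step needs regioselectivity (oxygen at C8a, acyl at C4a), which the inductive effect and ring distortion caused by the alkoxy group next to the aryne bond secure, and chemoselectivity for ring closure over protonation, α-deprotonation with β-elimination or retro-aldol cleavage, which the aprotic silyl ether protocol, the six-membered proximity of the ester, the low stationary alkoxide concentration under slow fluoride addition and the reluctance of an ester aldolate to fragment secure.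

Step 14
Reactants: 20 (2S)-5,7-bis(methoxymethoxy)-2-{4-(methoxymethoxy)-3-[(2E)-7-(methoxymethoxy)-3,7-dimethyloct-2-en-1-yl]phenyl}-2,3-dihydro-4H-chromen-4-one
Product: 21 (2S)-5,7-dihydroxy-2-{4-hydroxy-3-[(2E)-7-hydroxy-3,7-dimethyloct-2-en-1-yl]phenyl}-2,3-dihydro-4H-chromen-4-one
Conditions: 3 M aq. HCl/MeOH (1:5), 40 °C
Reagents that add atoms: none
Why: Acid-catalysed transacetalisation of the four MOM ethers to dimethoxymethane in methanol is a standard final step for prenylated flavanones, and at 40 °C the olefin, the tertiary alcohol and the C2 stereocentre should survive.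

**Compound list**

1 | phloroglucinol | Oc1cc(O)cc(O)c1 | starting material
2 | 3,5-bis(methoxymethoxy)phenol | COCOc1cc(O)cc(OCOC)c1 | intermediate
3 | 2-bromo-3,5-bis(methoxymethoxy)phenol | COCOc1cc(O)c(Br)c(OCOC)c1 | intermediate
4 | [2-bromo-3,5-bis(methoxymethoxy)phenoxy]trimethylsilane | COCOc1cc(O[Si](C)(C)C)c(Br)c(OCOC)c1 | intermediate
5 | [2,4-bis(methoxymethoxy)-6-(trimethylsilyloxy)phenyl]lithium (aryllithium) | COCOc1cc(O[Si](C)(C)C)c([Li])c(OCOC)c1 | intermediate
6 | lithium 3,5-bis(methoxymethoxy)-2-(trimethylsilyl)phenolate | COCOc1cc([O-])c([Si](C)(C)C)c(OCOC)c1.[Li+] | intermediate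
7 | 3,5-bis(methoxymethoxy)-2-(trimethylsilyl)phenyl trifluoromethanesulfonate | COCOc1cc(OCOC)c([Si](C)(C)C)c(OS(=O)(=O)C(F)(F)F)c1 | intermediate
8 | geranyl acetate, (2E)-3,7-dimethylocta-2,6-dien-1-yl acetate | CC(C)=CCC/C(C)=C/COC(C)=O | starting material
9 | (2E)-6-(acetoxymercurio)-7-hydroxy-3,7-dimethyloct-2-en-1-yl acetate (organomercurial acetate) | C/C(=C\COC(C)=O)CCC([Hg]OC(C)=O)C(C)(C)O | intermediate
10 | (2E)-7-hydroxy-3,7-dimethyloct-2-en-1-yl acetate | C/C(=C\COC(C)=O)CCCC(C)(C)O | intermediate
11 | (2E)-7-(methoxymethoxy)-3,7-dimethyloct-2-en-1-yl acetate | C/C(=C\COC(C)=O)CCCC(C)(C)OCOC | intermediate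
12 | 1-(3-bromo-4-hydroxyphenyl)ethan-1-one | CC(=O)c1ccc(O)c(Br)c1 | starting material
13 | 1-[3-bromo-4-(methoxymethoxy)phenyl]ethan-1-one | CC(=O)c1ccc(OCOC)c(Br)c1 | intermediate
14 | 1-[4-(methoxymethoxy)-3-(4,4,5,5-tetramethyl-1,3,2-dioxaborolan-2-yl)phenyl]ethan-1-one | CC(=O)c1ccc(OCOC)c(B2OC(C)(C)C(C)(C)O2)c1 | intermediate
15 | 1-{4-(methoxymethoxy)-3-[(2E)-7-(methoxymethoxy)-3,7-dimethyloct-2-en-1-yl]phenyl}ethan-1-one | C/C(=C\Cc1cc(C(C)=O)ccc1OCOC)CCCC(C)(C)OCOC | intermediate
16 | methyl 3-{4-(methoxymethoxy)-3-[(2E)-7-(methoxymethoxy)-3,7-dimethyloct-2-en-1-yl]phenyl}-3-oxopropanoate | C/C(=C\Cc1cc(C(=O)CC(=O)OC)ccc1OCOC)CCCC(C)(C)OCOC | intermediate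
17 | methyl (3S)-3-hydroxy-3-{4-(methoxymethoxy)-3-[(2E)-7-(methoxymethoxy)-3,7-dimethyloct-2-en-1-yl]phenyl}propanoate | C/C(=C\Cc1cc([C@@H](O)CC(=O)OC)ccc1OCOC)CCCC(C)(C)OCOC | intermediate
18 | methyl (3S)-3-{4-(methoxymethoxy)-3-[(2E)-7-(methoxymethoxy)-3,7-dimethyloct-2-en-1-yl]phenyl}-3-[(trimethylsilyl)oxy]propanoate | C/C(=C\Cc1cc([C@@H](O[Si](C)(C)C)CC(=O)OC)ccc1OCOC)CCCC(C)(C)OCOC | intermediate
19 | 3,5-bis(methoxymethoxy)benzyne | COCOC1=CC(OCOC)=CC#C1 | intermediate
20 | (2S)-5,7-bis(methoxymethoxy)-2-{4-(methoxymethoxy)-3-[(2E)-7-(methoxymethoxy)-3,7-dimethyloct-2-en-1-yl]phenyl}-2,3-dihydro-4H-chromen-4-one | C/C(=C\Cc1cc([C@@H]2CC(=O)c3c(OCOC)cc(OCOC)cc3O2)ccc1OCOC)CCCC(C)(C)OCOC | intermediate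
21 | (2S)-5,7-dihydroxy-2-{4-hydroxy-3-[(2E)-7-hydroxy-3,7-dimethyloct-2-en-1-yl]phenyl}-2,3-dihydro-4H-chromen-4-one | C/C(=C\Cc1cc([C@@H]2CC(=O)c3c(O)cc(O)cc3O2)ccc1O)CCCC(C)(C)O | target

**Count**

Total steps: 14. Longest linear sequence: 8 steps (steps 7–14 from 12, or equally steps 5, 6 and 9–14 from 8).

**Steps most likely to fail**

Step 13. The C4a aryl anion may be protonated, or may remove an α-hydrogen of the ester (followed by β-elimination of the aryloxide), faster than it acylates. The flavanone may also open by base-mediated retro-oxa-Michael reaction with loss of configuration at C2. The fallback makes the two bonds one after the other by known reactions and sets out from β-keto ester 16 and bromophenol 3. Transfer hydrogenation of 16 with the enantiomeric catalyst RuCl[(R,R)-TsDPEN](p-cymene) in HCO2H/Et3N gives methyl (3R)-3-hydroxy-3-{4-(methoxymethoxy)-3-[(2E)-7-(methoxymethoxy)-3,7-dimethyloct-2-en-1-yl]phenyl}propanoate F1. Mitsunobu etherification of F1 with 3 (PPh3, DIAD, toluene, 0 °C) inverts the carbinol and gives methyl (3S)-3-[2-bromo-3,5-bis(methoxymethoxy)phenoxy]-3-{4-(methoxymethoxy)-3-[(2E)-7-(methoxymethoxy)-3,7-dimethyloct-2-en-1-yl]phenyl}propanoate F2. Bromine–lithium exchange (n-BuLi, THF, −100 °C) followed by Parham cyclization of the aryllithium onto the ester closes ring C, and the route is rejoined at 20.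

Step 9. Ionisation of the allylic acetate may be slower than protodeboronation of the ortho-alkoxy arylboronate, the acetate may be saponified by the aqueous base, or the π-allyl intermediate may isomerise with erosion of the E geometry. The fallback replaces the acetate by a bromide, which undergoes fast oxidative addition under anhydrous conditions, and sets out from 11. Methanolysis (K2CO3, MeOH, rt) gives (2E)-7-(methoxymethoxy)-3,7-dimethyloct-2-en-1-ol F3. Bromination (CBr4, PPh3, CH2Cl2, 0 °C) gives (2E)-1-bromo-7-(methoxymethoxy)-3,7-dimethyloct-2-ene F4. Coupling of F4 with boronate 14 (Pd(dppf)Cl2, CsF, THF, 40 °C) rejoins the route at 15.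

Step 14. The longer acid exposure needed for the aliphatic MOM ether may promote cyclization of the side-chain olefin onto the neighbouring 4'-hydroxyl (chroman formation) or ionisation of the tertiary carbinol (elimination or methyl ether formation). The fallback stages the deprotection with two different mechanisms and sets out from 20. NaHSO4–SiO2 in CH2Cl2 at rt should cleave only the three phenolic MOM ethers and give (2S)-5,7-dihydroxy-2-{4-hydroxy-3-[(2E)-7-(methoxymethoxy)-3,7-dimethyloct-2-en-1-yl]phenyl}-2,3-dihydro-4H-chromen-4-one F5. ZnBr2 and n-PrSH in CH2Cl2 at 0 °C then remove the tertiary alkyl MOM ether by thiol capture within minutes, and the route is rejoined at 21.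

**Further compounds**

F1 | step 13 | methyl (3R)-3-hydroxy-3-{4-(methoxymethoxy)-3-[(2E)-7-(methoxymethoxy)-3,7-dimethyloct-2-en-1-yl]phenyl}propanoate | C/C(=C\Cc1cc([C@H](O)CC(=O)OC)ccc1OCOC)CCCC(C)(C)OCOC
F2 | step 13 | methyl (3S)-3-[2-bromo-3,5-bis(methoxymethoxy)phenoxy]-3-{4-(methoxymethoxy)-3-[(2E)-7-(methoxymethoxy)-3,7-dimethyloct-2-en-1-yl]phenyl}propanoate | C/C(=C\Cc1cc([C@@H](Oc2cc(OCOC)cc(OCOC)c2Br)CC(=O)OC)ccc1OCOC)CCCC(C)(C)OCOC
F3 | step 9 | (2E)-7-(methoxymethoxy)-3,7-dimethyloct-2-en-1-ol | C/C(=C\CO)CCCC(C)(C)OCOC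
F4 | step 9 | (2E)-1-bromo-7-(methoxymethoxy)-3,7-dimethyloct-2-ene | C/C(=C\CBr)CCCC(C)(C)OCOC
F5 | step 14 | (2S)-5,7-dihydroxy-2-{4-hydroxy-3-[(2E)-7-(methoxymethoxy)-3,7-dimethyloct-2-en-1-yl]phenyl}-2,3-dihydro-4H-chromen-4-one | C/C(=C\Cc1cc([C@@H]2CC(=O)c3c(O)cc(O)cc3O2)ccc1O)CCCC(C)(C)OCOC
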